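**Retrosynthetic overview**

1. Target 29 ⇐ silyl ether 28 ⇐ aldehyde 26. The C5–C6 bond is made by an intramolecular Ni/Cr-mediated alkenyl iodide–aldehyde coupling; the C6 alkoxide then lactonises onto the C12 acrylate ester, so ring A (ten-membered carbocycle) and ring C (12,6-α-methylene-γ-lactone) close in one operation and C6 is set.
2. Enabling feature: C5 is the sp2 CH end of the ring-cis C4=C5 alkene (so an (E)-alkenyl iodide that keeps its geometry), and C6 is a carbinol carbon whose oxygen lies γ to C12. The preformed butenolide (ring B, tying C8 to C10) and the cis alkene fold the chain.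
3. 26 ⇐ 18 + 22: syn-selective, catalyst-controlled chromium 2-(alkoxycarbonyl)allylation forms C7–C8, sets C7 and C8, and closes ring B.
4. 18 ⇐ 15 (silyl-directed singlet-oxygen opening of a 3-furyl ester) ⇐ 7 + 10 (furyllithium addition, oxidation, asymmetric transfer hydrogenation for C1).
5. 7 ⇐ diethyl allylmalonate (iodoform route to the (E)-β-iodoacrylate). Ring order: B first, then A and C together.

Key step: step 18

Numbering used (germacrane): C1 CH–O-isobutyrate; C2, C3 CH2; C4 (=C carrying C15H2OH); C5 (=CH); C6 (CH–O of the α-methylene lactone); C7; C8 (CH–O of the butenolide); C9 (=CH); C10; C11 (=C13H2); C12 and C14 the lactone carbonyls.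

Assumption: in step 16 the ligand enantiomer named is taken to be the one that sends the allyl group to the Si face of the C8 aldehyde; if the sense proved opposite, its mirror image would be used.

**Route**

Step 1
Reactants: 1 diethyl allylmalonate
Product: 2 diethyl 2-allyl-2-(diiodomethyl)malonate
Conditions: NaH, Et2O, reflux; then CHI3, reflux
Reagents that add atoms: iodoform IC(I)I
Why: C-alkylation of the sodium malonate by iodoform (diiodomethylation of a 2-substituted malonate, the first half of the classical route to (E)-3-iodo-2-alkylacrylic acids); no stereocentre is formed.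

Step 2
Reactants: 2 diethyl 2-allyl-2-(diiodomethyl)malonate
Product: 3 (2E)-2-(iodomethylidene)pent-4-enoic acid
Conditions: KOH, EtOH/H2O (3:1), reflux; then aq. HCl
Reagents that add atoms: potassium hydroxide [K+].[OH-] (one carboxyl oxygen)
Why: saponification followed by decarboxylative Grob-type loss of iodide should give the β-iodoacrylic acid as the E isomer (iodine trans to CO2H, cis to the allyl group), as for the 2-methyl analogue.

Step 3
Reactants: 3 (2E)-2-(iodomethylidene)pent-4-enoic acid
Product: 4 (2E)-2-(iodomethylidene)pent-4-en-1-ol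
Conditions: LiAlH4, Et2O, 0 °C
Reagents that add atoms: none
Why: hydride reduction of the conjugated acid to the allylic alcohol, standard for 3-iodoacrylic acids, should leave the alkenyl iodide and its geometry untouched.

Step 4
Reactants: 4 (2E)-2-(iodomethylidene)pent-4-en-1-ol
Product: 5 tert-butyldiphenylsilyl ether of 4
Conditions: tBuPh2SiCl, imidazole, DMF, rt
Reagents that add atoms: tert-butyl(chloro)diphenylsilane CC(C)(C)[Si](Cl)(c1ccccc1)c1ccccc1
Why: silylation of the primary alcohol gives an acid-stable ether that will outlast the later acetal hydrolysis.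

Step 5
Reactants: 5 tert-butyldiphenylsilyl ether of 4
Product: 6 (4E)-4-(silyloxymethyl)-5-iodopent-4-en-1-ol
Conditions: 9-BBN, THF, rt; then NaOH, H2O2, 0 °C
Reagents that add atoms: hydrogen peroxide OO
Why: hydroboration–oxidation, in which 9-BBN takes only the monosubstituted terminal alkene (anti-Markovnikov) and not the trisubstituted iodoalkene.

Step 6
Reactants: 6 (4E)-4-(silyloxymethyl)-5-iodopent-4-en-1-ol
Product: 7 (4E)-4-(silyloxymethyl)-5-iodopent-4-enal
Conditions: Dess–Martin periodinane, CH2Cl2, rt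
Reagents that add atoms: none
Why: Dess–Martin oxidation of the primary alcohol stops at the aldehyde (C1) and does not touch the iodoalkene.

Step 7
Reactants: 8 3-bromofuran
Product: 10 (3-bromofuran-2-yl)trimethylsilane, via 3-bromo-2-lithiofuran 9 (not isolated)
Conditions: LiN(iPr)2, THF, −78 °C; then Me3SiCl
Reagents that add atoms: chlorotrimethylsilane C[Si](C)(C)Cl
Why: directed deprotonation at C2, the position flanked by oxygen and bromine, and silylation place the silyl group that later fixes the site of the lactone carbonyl.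

Step 8
Reactants: 10 (3-bromofuran-2-yl)trimethylsilane; 7 (4E)-4-(silyloxymethyl)-5-iodopent-4-enal
Product: 12 racemic furyl carbinol, via [2-(trimethylsilyl)furan-3-yl]lithium 11 (not isolated)
Conditions: n-BuLi, Et2O, −78 °C; then 7, −78 °C; H2O
Reagents that add atoms: none
Why: bromine–lithium exchange gives a 3-furyllithium that the silyl group keeps from migrating to C2 and that adds to the aldehyde faster than it exchanges with the alkenyl iodide at −78 °C; C1 is formed racemic here and is corrected in steps 9 and 10.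

Step 9
Reactants: 12 racemic furyl carbinol
Product: 13 furyl ketone
Conditions: Dess–Martin periodinane, CH2Cl2, rt
Reagents that add atoms: none
Why: Dess–Martin oxidation of the secondary carbinol removes the uncontrolled C1 centre.

Step 10
Reactants: 13 furyl ketone
Product: 14 (1S)-furyl carbinol
Conditions: RuCl(p-cymene)[(S,S)-TsDPEN] (2 mol %), HCO2H/Et3N (5:2), rt
Reagents that add atoms: none
Why: Noyori asymmetric transfer hydrogenation of a heteroaryl alkyl ketone, in which the (S,S) catalyst should give the (S)-carbinol (furyl as the aryl-type group, CH2 chain as the small group), setting C1.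

Step 11
Reactants: 14 (1S)-furyl carbinol
Product: 15 (1S)-furyl isobutyrate
Conditions: iPrCOCl, pyridine, DMAP (cat.), CH2Cl2, 0 °C
Reagents that add atoms: 2-methylpropanoyl chloride CC(C)C(Cl)=O
Why: acylation with retention at C1 installs the isobutyrate of the target early, so no protecting group is needed on O1.

Step 12
Reactants: 15 (1S)-furyl isobutyrate
Product: 17 α-substituted γ-hydroxybutenolide, via furan endoperoxide 16 (not isolated)
Conditions: O2, hν, tetraphenylporphyrin (cat.), CH2Cl2, −78 °C; then H2O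
Reagents that add atoms: dioxygen O=O
Why: [4+2] addition of singlet oxygen to the furan (far more reactive than the iodoalkene) and silyl migration to the peroxide oxygen turn the silylated carbon into the carbonyl C14, so the carbonyl ends up next to the substituted carbon C10 (silyl-directed γ-hydroxybutenolide synthesis); the hemiacetal carbon C8 forms as an inconsequential epimer mixture.

Step 13
Reactants: 17 α-substituted γ-hydroxybutenolide
Product: 18 methyl (Z)-4-oxobut-2-enoate carrying the C1 side chain at C10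
Conditions: Me3SiCHN2, toluene/MeOH (4:1), 0 °C
Reagents that add atoms: (trimethylsilyl)diazomethane C[Si](C)(C)C=[N+]=[N-]
Why: diazoalkane O-methylation of the carboxylic acid form of the ring–chain tautomeric pseudo-acid traps the open aldehyde ester, with C8 and C14 cis as in the ring.

Step 14
Reactants: 19 methyl acrylate; 20 2,2-dimethoxyacetaldehyde
Product: 21 racemic methyl 3-hydroxy-4,4-dimethoxy-2-methylidenebutanoate
Conditions: DABCO (0.3 equiv), dioxane/H2O, rt
Reagents that add atoms: none
Why: Morita–Baylis–Hillman reaction with a reactive α,α-dialkoxy aldehyde; the carbinol centre becomes sp2 in the next step.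

Step 15
Reactants: 21 racemic Morita–Baylis–Hillman alcohol
Product: 22 methyl (2Z)-2-(bromomethyl)-4,4-dimethoxybut-2-enoate
Conditions: NBS, Me2S, CH2Cl2, 0 °C to rt
Reagents that add atoms: N-bromosuccinimide O=C1CCC(=O)N1Br
Why: Corey–Kim-type activation of the alcohol and SN2' attack of bromide (allylic transposition of Morita–Baylis–Hillman alcohols) should give the thermodynamically preferred Z bromide with the acetal carbon cis to CH2Br under non-acidic conditions.

Step 16
Reactants: 18 methyl (Z)-4-oxobut-2-enoate; 22 methyl (2Z)-2-(bromomethyl)-4,4-dimethoxybut-2-enoate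
Product: 25 butenolide acetal ester (1S,7R,8R), via open-chain silyl ether 23 (not isolated), via open-chain hydroxy diester 24 (not isolated)
Conditions: CrCl2 (10 mol %), (S,S)-3,6-diphenyl-1,8-bis(4-isopropyl-4,5-dihydrooxazol-2-yl)carbazole (12 mol %), Mn, Me3SiCl, iPr2NEt, THF, 0 °C; then PPTS, MeOH, rt
Reagents that add atoms: none
Why: catalytic asymmetric Nozaki–Hiyama 2-(alkoxycarbonyl)allylation, in which the chromium-bound allyl unit keeps its C6 substituent cis to the metal-bearing CH2 and reacts through a closed Zimmerman–Traxler chair to give the syn C7/C8 adduct, the ligand directs it to the Si face of the C8 aldehyde (reagent control over the remote C1 centre), and after desilylation the (Z)-γ-hydroxy enoate closes spontaneously to butenolide ring B rather than onto C12 because O8 and C14 are held cis and coplanar.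

Step 17
Reactants: 25 butenolide acetal ester
Product: 26 butenolide aldehyde ester (C6 aldehyde)
Conditions: LiBF4, MeCN/H2O (50:1), rt
Reagents that add atoms: water O
Why: Lewis-acid-assisted hydrolysis of the dimethyl acetal under near-neutral conditions, chosen to limit epimerisation at C7 and migration of the C11=C13 double bond; silyl ether, esters and butenolide are inert.

Step 18
Reactants: 26 butenolide aldehyde ester
Product: 28 tricyclic dilactone silyl ether, via macrocyclic hydroxy ester 27 (not isolated)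
Conditions: CrCl2 (10 equiv), NiCl2 (0.1 equiv), DMSO/THF (3:1), 0.002 M, rt, slow addition of 26; then 0.5 M aq. HCl
Reagents that add atoms: none
Why: NiCl2 is reduced by CrCl2 to zerovalent nickel, which inserts into the C5–I bond; transmetalation gives an alkenyl trivalent-chromium species that adds to the C6 aldehyde with retention of the alkene geometry, and the chromium alkoxide (free alcohol after the acidic work-up) acylates on the C12 methyl ester, the closest known reaction type being the Nozaki–Hiyama–Kishi macrocyclisation of alkenyl iodide–aldehydes to medium carbocycles combined with the lactonisation of γ-hydroxy α-methylene esters. Ring A closes in the 10-exo-trig mode at the aldehyde carbon (C5–C6 bond, with C4=C5 ending endocyclic and ring-cis) and ring C in the 5-exo-trig mode by attack of O6 on C12 with loss of methanol. The only new stereocentre, C6, is controlled by the neighbouring C7 centre inside the cyclic transition state: the chromium-bound oxygen and the C7 acrylate arm sit on the outside of the forming ring with H6 and H7 antiperiplanar, which is attack on the Re face and should give the 6R, 6,7-trans arrangement. The step needs chemoselectivity for the aldehyde over two esters, a lactone and two Michael acceptors, which alkenylchromium reagents have, and it needs ring closure to beat oligomerisation. This is secured by high dilution and by the substrate itself: the ring-cis C4=C5 bond and the flat butenolide ring B, which ties C8 to C10, fold the tether so that C5 and C6 are held close.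

Step 19
Reactants: 28 tricyclic dilactone silyl ether
Product: 29 target
Conditions: HF·pyridine, pyridine, THF, 0 °C to rt
Reagents that add atoms: none
Why: fluoride cleavage of the primary silyl ether under buffered acidic conditions should spare both lactones, the isobutyrate and the Michael acceptors; no stereocentre is touched.

**Compound list**

1 | diethyl 2-(prop-2-en-1-yl)propanedioate (diethyl allylmalonate) | C=CCC(C(=O)OCC)C(=O)OCC | starting material
2 | diethyl 2-(diiodomethyl)-2-(prop-2-en-1-yl)propanedioate | C=CCC(C(I)I)(C(=O)OCC)C(=O)OCC | intermediate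
3 | (2E)-2-(iodomethylidene)pent-4-enoic acid | C=CC/C(=C\I)C(=O)O | intermediate
4 | (2E)-2-(iodomethylidene)pent-4-en-1-ol | C=CC/C(=C\I)CO | intermediate
5 | tert-butyl{[(2E)-2-(iodomethylidene)pent-4-en-1-yl]oxy}diphenylsilane | C=CC/C(=C\I)CO[Si](c1ccccc1)(c1ccccc1)C(C)(C)C | intermediate
6 | (4E)-4-{[tert-butyl(diphenyl)silyl]oxymethyl}-5-iodopent-4-en-1-ol | OCCC/C(=C\I)CO[Si](c1ccccc1)(c1ccccc1)C(C)(C)C | intermediate
7 | (4E)-4-{[tert-butyl(diphenyl)silyl]oxymethyl}-5-iodopent-4-enal | O=CCC/C(=C\I)CO[Si](c1ccccc1)(c1ccccc1)C(C)(C)C | intermediate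
8 | 3-bromofuran | Brc1ccoc1 | starting material
9 | 3-bromo-2-lithiofuran (not isolated) | [Li]c1occc1Br | intermediate
10 | (3-bromofuran-2-yl)trimethylsilane | C[Si](C)(C)c1occc1Br | intermediate
11 | [2-(trimethylsilyl)furan-3-yl]lithium (not isolated) | [Li]c1ccoc1[Si](C)(C)C | intermediate
12 | racemic (4E)-4-{[tert-butyl(diphenyl)silyl]oxymethyl}-5-iodo-1-[2-(trimethylsilyl)furan-3-yl]pent-4-en-1-ol | CC(C)(C)[Si](c1ccccc1)(c1ccccc1)OC/C(=C/I)CCC(O)c1ccoc1[Si](C)(C)C | intermediate
13 | (4E)-4-{[tert-butyl(diphenyl)silyl]oxymethyl}-5-iodo-1-[2-(trimethylsilyl)furan-3-yl]pent-4-en-1-one | CC(C)(C)[Si](c1ccccc1)(c1ccccc1)OC/C(=C/I)CCC(=O)c1ccoc1[Si](C)(C)C | intermediate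
14 | (1S,4E)-4-{[tert-butyl(diphenyl)silyl]oxymethyl}-5-iodo-1-[2-(trimethylsilyl)furan-3-yl]pent-4-en-1-ol | CC(C)(C)[Si](c1ccccc1)(c1ccccc1)OC/C(=C/I)CC[C@H](O)c1ccoc1[Si](C)(C)C | intermediate
15 | (1S,4E)-4-{[tert-butyl(diphenyl)silyl]oxymethyl}-5-iodo-1-[2-(trimethylsilyl)furan-3-yl]pent-4-en-1-yl 2-methylpropanoate | CC(C)(C)[Si](c1ccccc1)(c1ccccc1)OC/C(=C/I)CC[C@H](OC(=O)C(C)C)c1ccoc1[Si](C)(C)C | intermediate
16 | 2,5-endoperoxide of furan 15 (1-trimethylsilyl-2,3,7-trioxabicyclo[2.2.1]hept-5-ene with the side chain on C6; not isolated) | C[Si](C)(C)C12OOC(O1)C=C2[C@@H](OC(=O)C(C)C)CC/C(=C\I)CO[Si](c1ccccc1)(c1ccccc1)C(C)(C)C | intermediate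
17 | (1S,4E)-4-{[tert-butyl(diphenyl)silyl]oxymethyl}-1-(5-hydroxy-2-oxo-2,5-dihydrofuran-3-yl)-5-iodopent-4-en-1-yl 2-methylpropanoate (hemiacetal epimers) | O=C1OC(O)C=C1[C@@H](OC(=O)C(C)C)CC/C(=C\I)CO[Si](c1ccccc1)(c1ccccc1)C(C)(C)C | intermediate
18 | methyl (2Z)-2-[(1S,4E)-4-{[tert-butyl(diphenyl)silyl]oxymethyl}-5-iodo-1-(2-methylpropanoyloxy)pent-4-en-1-yl]-4-oxobut-2-enoate | COC(=O)/C(=C\C=O)[C@@H](OC(=O)C(C)C)CC/C(=C\I)CO[Si](c1ccccc1)(c1ccccc1)C(C)(C)C | intermediate
19 | methyl prop-2-enoate (methyl acrylate) | C=CC(=O)OC | starting material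
20 | 2,2-dimethoxyacetaldehyde | COC(OC)C=O | starting material
21 | racemic methyl 3-hydroxy-4,4-dimethoxy-2-methylidenebutanoate | COC(=O)C(=C)C(O)C(OC)OC | intermediate
22 | methyl (2Z)-2-(bromomethyl)-4,4-dimethoxybut-2-enoate | COC(=O)/C(CBr)=C/C(OC)OC | intermediate
23 | O8-trimethylsilyl ether of 24 (not isolated) | COC(=O)/C(=C\[C@@H](O[Si](C)(C)C)[C@@H](C(=C)C(=O)OC)C(OC)OC)[C@@H](OC(=O)C(C)C)CC/C(=C\I)CO[Si](c1ccccc1)(c1ccccc1)C(C)(C)C | intermediate
24 | dimethyl (2Z,4R,5R)-2-[(1S,4E)-4-{[tert-butyl(diphenyl)silyl]oxymethyl}-5-iodo-1-(2-methylpropanoyloxy)pent-4-en-1-yl]-5-(dimethoxymethyl)-4-hydroxy-6-methylidenehept-2-enedioate (not isolated) | COC(=O)/C(=C\[C@@H](O)[C@@H](C(=C)C(=O)OC)C(OC)OC)[C@@H](OC(=O)C(C)C)CC/C(=C\I)CO[Si](c1ccccc1)(c1ccccc1)C(C)(C)C | intermediate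
25 | methyl 2-[(1R)-1-{(2R)-4-[(1S,4E)-4-{[tert-butyl(diphenyl)silyl]oxymethyl}-5-iodo-1-(2-methylpropanoyloxy)pent-4-en-1-yl]-5-oxo-2,5-dihydrofuran-2-yl}-2,2-dimethoxyethyl]prop-2-enoate | COC(=O)C(=C)[C@@H](C(OC)OC)[C@@H]1OC(=O)C(=C1)[C@@H](OC(=O)C(C)C)CC/C(=C\I)CO[Si](c2ccccc2)(c2ccccc2)C(C)(C)C | intermediate
26 | methyl (3R)-3-{(2R)-4-[(1S,4E)-4-{[tert-butyl(diphenyl)silyl]oxymethyl}-5-iodo-1-(2-methylpropanoyloxy)pent-4-en-1-yl]-5-oxo-2,5-dihydrofuran-2-yl}-2-methylidene-4-oxobutanoate | COC(=O)C(=C)[C@@H](C=O)[C@@H]1OC(=O)C(=C1)[C@@H](OC(=O)C(C)C)CC/C(=C\I)CO[Si](c2ccccc2)(c2ccccc2)C(C)(C)C | intermediate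
27 | macrocyclic hydroxy ester: methyl 2-substituted acrylate of the (1S,6R,7S,8R,4E,9Z) ten-membered ring bearing 6-OH, 1-O-isobutyrate, 15-O-silyl and the 14,8-butenolide (not isolated) | COC(=O)C(=C)[C@H]1[C@H](O)/C=C(/CO[Si](c2ccccc2)(c2ccccc2)C(C)(C)C)CC[C@H](OC(=O)C(C)C)C2=C[C@H]1OC2=O | intermediate
28 | 15-O-[tert-butyl(diphenyl)silyl] ether of 29 | C=C1C(=O)O[C@@H]2/C=C(/CO[Si](c3ccccc3)(c3ccccc3)C(C)(C)C)CC[C@H](OC(=O)C(C)C)C3=C[C@@H](OC3=O)[C@@H]12 | intermediate
29 | (1S,6R,7S,8R,4E,9Z)-15-hydroxy-1-(2-methylpropanoyloxy)germacra-4,9,11(13)-triene-12,6:14,8-diolide | C=C1C(=O)O[C@@H]2/C=C(/CO)CC[C@H](OC(=O)C(C)C)C3=C[C@@H](OC3=O)[C@@H]12 | target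

**Step count and risks**

Total step count: 19. Longest linear sequence: 16 steps (1–6, 8–13, 16–19); steps 7, 14 and 15 are side branches.

Three steps most likely to fail:

Step 18. Intermolecular coupling may compete with ten-membered ring closure, and attack on the wrong face of the C6 aldehyde (or epimerisation at C7 before ring closure) would erode the 6,7-trans relationship. Fallback, setting out from 26 and coming back at 28: the stereocentre is set by reagent-controlled reduction instead of in the ring closure. The same Ni/Cr coupling is quenched at pH 7 so that the hydroxy esters stay open; this gives 27 together with its C6 epimer, the macrocyclic 6-epi-hydroxy ester F1. The mixture is oxidised with Dess–Martin periodinane to the macrocyclic enone F2. Reduction with (R)-2-methyl-CBS-oxazaborolidine and catecholborane (alkenyl branch as the large group) should return 27 alone, and PPTS in CH2Cl2 closes ring C to 28.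

Step 16. The chiral chromium complex may not control the aldehyde face well enough next to the remote C1 centre, and vinylogous loss of methoxide from the allylmetal or pinacol-type coupling of the enal may compete. Fallback, setting out from 15 and coming back at 25: C7–C8 is made by organocatalysis. Peracetic acid (NaOAc, CH2Cl2, 0 °C) converts the 2-silylfuran into the α-substituted butenolide F3 (silyl-directed furan-to-butenolide oxidation). iPr3SiOTf and iPr2NEt give the 2-(triisopropylsilyloxy)furan F4. An iminium-catalysed Mukaiyama–Michael addition to (2E)-4,4-dimethoxybut-2-enal [(2S,5S)-5-benzyl-2-tert-butyl-3-methylimidazolidin-4-one·2,4-dinitrobenzoic acid, CH2Cl2/H2O, −70 °C] should form C7–C8 with catalyst control of the enal face and syn selectivity, giving the butenolide aldehyde F5. α-Methylenation with Eschenmoser's salt and iPr2NEt gives the 2-substituted acrolein F6, Pinnick oxidation (NaClO2, NaH2PO4, 2-methylbut-2-ene) the acrylic acid F7, and Me3SiCHN2 returns 25.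

Step 17. Acid may cause epimerisation at C7 or migration of the C11=C13 double bond into conjugation while the acetal is opened. Fallback, setting out from 18 and 19 and coming back at 26: C6 is carried at the alcohol oxidation level and oxidised under neutral conditions. Morita–Baylis–Hillman reaction of 19 with (tert-butyldimethylsilyloxy)acetaldehyde gives the silyloxy alcohol F8, and NBS/Me2S the (Z)-allyl bromide F9. Chromium-catalysed allylation of 18 as in step 16 proceeds through the open-chain silyl ether F10 and the open-chain hydroxy diester F11 to the butenolide silyl ether F12. HF·pyridine buffered with pyridine at 0 °C removes the primary tert-butyldimethylsilyl group in the presence of the tert-butyldiphenylsilyl ether to give the primary alcohol F13, which is oxidised at once with Dess–Martin periodinane to 26.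

Further compounds

F1 | step 18 | macrocyclic 6-epi-hydroxy ester (6S epimer of 27) | COC(=O)C(=C)[C@H]1[C@@H](O)/C=C(/CO[Si](c2ccccc2)(c2ccccc2)C(C)(C)C)CC[C@H](OC(=O)C(C)C)C2=C[C@H]1OC2=O
F2 | step 18 | macrocyclic enone (6-oxo analogue of 27) | COC(=O)C(=C)[C@H]1C(=O)/C=C(/CO[Si](c2ccccc2)(c2ccccc2)C(C)(C)C)CC[C@H](OC(=O)C(C)C)C2=C[C@H]1OC2=O
F3 | step 16 | (1S,4E)-4-{[tert-butyl(diphenyl)silyl]oxymethyl}-5-iodo-1-(2-oxo-2,5-dihydrofuran-3-yl)pent-4-en-1-yl 2-methylpropanoate | O=C1OCC=C1[C@@H](OC(=O)C(C)C)CC/C(=C\I)CO[Si](c2ccccc2)(c2ccccc2)C(C)(C)C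
F4 | step 16 | (1S,4E)-4-{[tert-butyl(diphenyl)silyl]oxymethyl}-5-iodo-1-[2-(triisopropylsilyloxy)furan-3-yl]pent-4-en-1-yl 2-methylpropanoate | CC(C)[Si](C(C)C)(C(C)C)Oc1occc1[C@@H](OC(=O)C(C)C)CC/C(=C\I)CO[Si](c2ccccc2)(c2ccccc2)C(C)(C)C
F5 | step 16 | butenolide aldehyde: (3R)-4,4-dimethoxy-3-[(2R)-butenolid-2-yl]butanal carrying the C1 side chain of 25 | O=CC[C@@H](C(OC)OC)[C@@H]1OC(=O)C(=C1)[C@@H](OC(=O)C(C)C)CC/C(=C\I)CO[Si](c2ccccc2)(c2ccccc2)C(C)(C)C
F6 | step 16 | 2-methylidene analogue of F5 (2-substituted acrolein) | O=CC(=C)[C@@H](C(OC)OC)[C@@H]1OC(=O)C(=C1)[C@@H](OC(=O)C(C)C)CC/C(=C\I)CO[Si](c2ccccc2)(c2ccccc2)C(C)(C)C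
F7 | step 16 | acrylic acid corresponding to ester 25 | OC(=O)C(=C)[C@@H](C(OC)OC)[C@@H]1OC(=O)C(=C1)[C@@H](OC(=O)C(C)C)CC/C(=C\I)CO[Si](c2ccccc2)(c2ccccc2)C(C)(C)C
F8 | step 17 | racemic methyl 4-{[tert-butyl(dimethyl)silyl]oxy}-3-hydroxy-2-methylidenebutanoate | COC(=O)C(=C)C(O)CO[Si](C)(C)C(C)(C)C
F9 | step 17 | methyl (2Z)-2-(bromomethyl)-4-{[tert-butyl(dimethyl)silyl]oxy}but-2-enoate | COC(=O)/C(CBr)=C/CO[Si](C)(C)C(C)(C)C
F10 | step 17 | open-chain silyl ether (O8-trimethylsilyl ether of F11; not isolated) | COC(=O)/C(=C\[C@@H](O[Si](C)(C)C)[C@@H](C(=C)C(=O)OC)CO[Si](C)(C)C(C)(C)C)[C@@H](OC(=O)C(C)C)CC/C(=C\I)CO[Si](c1ccccc1)(c1ccccc1)C(C)(C)C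
F11 | step 17 | open-chain hydroxy diester (C6 silyloxymethyl analogue of 24; not isolated) | COC(=O)/C(=C\[C@@H](O)[C@@H](C(=C)C(=O)OC)CO[Si](C)(C)C(C)(C)C)[C@@H](OC(=O)C(C)C)CC/C(=C\I)CO[Si](c1ccccc1)(c1ccccc1)C(C)(C)C
F12 | step 17 | butenolide silyl ether (C6 CH2O-tert-butyldimethylsilyl analogue of 25) | COC(=O)C(=C)[C@@H](CO[Si](C)(C)C(C)(C)C)[C@@H]1OC(=O)C(=C1)[C@@H](OC(=O)C(C)C)CC/C(=C\I)CO[Si](c2ccccc2)(c2ccccc2)C(C)(C)C
F13 | step 17 | primary alcohol (C6 CH2OH analogue of 26) | COC(=O)C(=C)[C@@H](CO)[C@@H]1OC(=O)C(=C1)[C@@H](OC(=O)C(C)C)CC/C(=C\I)CO[Si](c2ccccc2)(c2ccccc2)C(C)(C)C
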